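**Plan**

1. Retrosynthetic cuts: the fifteen O–CH3 bonds; the ring D–O–ring E aryl ether bond (Ullmann); ring D itself, at the C–C bond between its only CH carbon and the neighbouring C–OH carbon (thermal cyclobutenone ring expansion), then at the bond from the squarate carbon to the oxygenated vinyl carbon; last the A–O–B, B–O–C and E–O–F ether bonds.
2. Feature used (rings lettered A to F along the SMILES; ring D numbered C1 = carbon bearing the oxygen to ring C, C2 = CH, C3 to C5 = C–OH, C6 = carbon bearing the oxygen to ring E): C3, C4, C5 and C6 are four contiguous oxygenated carbons and map onto the four carbons of dimethyl squarate; C2–H and C1–O–ring C map onto the CH2 and the O-bearing carbon of a 1-aryloxyvinyl group.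
3. Forward: rings A, B and C are bought as oxygenated benzenes and joined by two Ullmann couplings; the A–B–C phenol becomes a 1-stannylvinyl ether, is lithiated and added to dimethyl squarate; thermolysis then closes ring D, the only ring made in the route.
4. Rings E and F are joined separately by a Chan–Lam coupling and attached to the unmasked ring D phenol by a last Ullmann coupling, followed by global demethylation.
5. Stereochemistry: the target has no stereocentre and no stereogenic double bond; the one stereocentre of the route (C4 of cyclobutenone 16, racemic) becomes an aromatic carbon in step 10.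

Key step: step 10

Abbreviation used in names: Ar = 4-[2,6-dimethoxy-4-(2,4,6-trimethoxyphenoxy)phenoxy]-2,6-dimethoxyphenyl, the permethylated A–B–C unit bonded through ring C.
Remark on the chemistry: cyclobutenone 16 is made and used as the racemate, because its only stereocentre is erased on aromatisation.

**Route**

Step 1
Reactants: 1 4-bromo-2,6-dimethoxyphenol
Product: 2 2-(benzyloxy)-5-bromo-1,3-dimethoxybenzene
Conditions: BnBr, K2CO3, DMF, rt
Reagents that add atoms: benzyl bromide, BrCc1ccccc1
Why: Williamson etherification masks the phenol so that this ring can act only as the electrophile in the Ullmann couplings that follow.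

Step 2
Reactants: 3 2,4,6-trimethoxyphenol; 2 2-(benzyloxy)-5-bromo-1,3-dimethoxybenzene
Product: 4 2-(benzyloxy)-1,3-dimethoxy-5-(2,4,6-trimethoxyphenoxy)benzene (A–B benzyl ether)
Conditions: CuI (10 mol%), picolinic acid (20 mol%), K3PO4, DMSO, 90 °C, argon
Reagents that add atoms: none
Why: Ullmann diaryl ether synthesis with a CuI/picolinate catalyst, a system established for di-ortho-substituted phenols and electron-rich aryl bromides, should join ring A to the unhindered C–Br carbon of ring B.

Step 3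
Reactants: 4 A–B benzyl ether
Product: 5 2,6-dimethoxy-4-(2,4,6-trimethoxyphenoxy)phenol (A–B phenol)
Conditions: H2 (1 atm), 10% Pd/C, EtOAc/MeOH, rt
Reagents that add atoms: none
Why: Hydrogenolysis of the benzyl aryl ether over palladium should free the ring B phenol while methyl ethers and diaryl ethers stay inert.

Step 4
Reactants: 5 A–B phenol; 2 2-(benzyloxy)-5-bromo-1,3-dimethoxybenzene
Product: 6 2-[4-(benzyloxy)-3,5-dimethoxyphenoxy]-1,3-dimethoxy-5-(2,4,6-trimethoxyphenoxy)benzene (A–B–C benzyl ether)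
Conditions: CuI (10 mol%), picolinic acid (20 mol%), K3PO4, DMSO, 100 °C, argon
Reagents that add atoms: none
Why: A second Ullmann diaryl ether synthesis of the same kind as step 2 should attach ring C, since the nucleophile is again a 2,6-dimethoxyphenoxide and the bromide is the same.

Step 5
Reactants: 6 A–B–C benzyl ether
Product: 7 4-[2,6-dimethoxy-4-(2,4,6-trimethoxyphenoxy)phenoxy]-2,6-dimethoxyphenol (ArOH, the A–B–C phenol)
Conditions: H2 (1 atm), 10% Pd/C, EtOAc/MeOH, rt
Reagents that add atoms: none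
Why: Benzyl ether hydrogenolysis as in step 3 should expose the ring C phenol whose oxygen becomes the ring C–O–ring D bridge.

Step 6
Reactants: 7 ArOH
Product: 8 (E)-1,2-dichlorovinyl ether ArO–C(Cl)=CHCl
Conditions: trichloroethylene, K2CO3, DMF, 70 °C
Reagents that add atoms: trichloroethylene, ClC=C(Cl)Cl
Why: Base converts trichloroethylene into dichloroacetylene in the flask and the phenoxide adds to it in anti fashion, the known route from phenols to aryl (E)-1,2-dichlorovinyl ethers.

Step 7
Reactants: 8 ArO–C(Cl)=CHCl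
Product: 11 aryl ethynyl ether ArO–C≡CH, via chloroalkyne 9 (not isolated), via lithium aryloxyacetylide 10 (not isolated)
Conditions: n-BuLi (2.3 equiv), THF, −78 to −40 °C; then H2O, −78 °C; used without storage
Reagents that add atoms: none
Why: Vinyl deprotonation with loss of LiCl gives the chloroalkyne, chlorine–lithium exchange gives the acetylide and protonation gives the terminal ynol ether, a known elimination sequence whose steps are faster at −78 °C than lithiation of the methoxyarene rings.

Step 8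
Reactants: 11 ArO–C≡CH
Product: 12 tributyl[1-(aryloxy)vinyl]stannane ArO–C(SnBu3)=CH2
Conditions: Bu3SnH (slow addition), Pd(PPh3)4 (2 mol%), THF, 0 °C to rt; chromatography on Et3N-deactivated silica
Reagents that add atoms: tributyltin hydride, CCCC[SnH](CCCC)CCCC
Why: Hydrostannation of 1-alkoxyalkynes under zerovalent palladium catalysis is a syn addition that places tin on the oxygen-bearing carbon, which here should give the 1-stannylvinyl ether.

Step 9
Reactants: 12 ArO–C(SnBu3)=CH2; 13 dimethyl squarate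
Product: 16 racemic 4-[(tert-butyldimethylsilyl)oxy]-2,3-dimethoxy-4-[1-(aryloxy)vinyl]cyclobut-2-en-1-one, via 1-aryloxyvinyllithium 14 (not isolated), via lithium alkoxide adduct 15 (not isolated)
Conditions: n-BuLi, THF, −78 °C; cannulated into 13, THF, −78 °C; then TBSOTf, −78 to −20 °C; chromatography on Et3N-deactivated silica
Reagents that add atoms: tert-butyldimethylsilyl trifluoromethanesulfonate, CC(C)(C)[Si](C)(C)OS(=O)(=O)C(F)(F)F
Why: Tin–lithium exchange should give the 1-oxyvinyllithium without arene metalation, 1,2-addition to one of the two equivalent squarate carbonyls and silylation of the tertiary alkoxide follow the usual preparation of 4-alkenyl-4-silyloxycyclobutenones, and the new stereocentre is formed racemic and is lost in step 10.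

Step 10
Reactants: 16 racemic 4-silyloxy-4-[1-(aryloxy)vinyl]cyclobutenone
Product: 19 4-[(tert-butyldimethylsilyl)oxy]-2,3-dimethoxy-5-(aryloxy)phenol (A–B–C–D tetramer), via dienylketene 17 (not isolated), via cyclohexadienone 18 (not isolated)
Conditions: toluene (degassed, 0.01 M), 110 °C, argon
Reagents that add atoms: none
Why: This is a Moore ring expansion, in which conrotatory 4π opening of the C1–C4 bond of the cyclobutenone gives (Z)-dienylketene 17, disrotatory 6π electrocyclisation joins the ketene carbon to the vinyl CH2 to give dienone 18, and enolisation gives phenol 19. The closest known reaction type is the thermolysis of squarate-derived 4-alkenyl- and 4-(1-alkoxyalkenyl)-4-silyloxycyclobutenones to mono-protected hydroquinones. Ring D is closed by the 6π electrocyclisation, the new bond running from the former carbonyl carbon (ring D C3) to the former CH2 carbon (ring D C2). No stereocentre is formed, and the racemic centre of 16 becomes an sp2 carbon. The step needs the vinyl group to turn inward, towards the ketene, and this is secured by the torquoselective outward rotation of the donor silyloxy group on the same carbon. Only the C1–C4 bond can open, so no regiochemical alternative exists, and the silyl ether holds the product at the stage where the two para oxygens of ring D remain different.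

Step 11
Reactants: 19 A–B–C–D silyloxy phenol
Product: 20 tert-butyldimethylsilyl ether of 2,3,4-trimethoxy-6-(aryloxy)phenol
Conditions: MeOH, PPh3, DIAD, THF, 0 °C to rt
Reagents that add atoms: methanol, CO
Why: Mitsunobu etherification methylates the unhindered new phenol under neutral conditions, so the aryl silyl ether cannot be cleaved or transferred as it might be with carbonate bases.

Step 12
Reactants: 20 silyl ether of 2,3,4-trimethoxy-6-(aryloxy)phenol
Product: 21 2,3,4-trimethoxy-6-(aryloxy)phenol (ring D phenol)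
Conditions: Bu4NF, AcOH, THF, 0 °C
Reagents that add atoms: none
Why: Fluoride cleaves the aryl silyl ether, and the acetic acid buffer protonates the electron-rich phenoxide at once so that it is not oxidised.

Step 13
Reactants: 1 4-bromo-2,6-dimethoxyphenol; 22 3,4,5-trimethoxyphenylboronic acid
Product: 23 5-bromo-1,3-dimethoxy-2-(3,4,5-trimethoxyphenoxy)benzene (E–F bromide)
Conditions: Cu(OAc)2 (1 equiv), pyridine, 4 Å molecular sieves, CH2Cl2, air, rt
Reagents that add atoms: none
Why: Chan–Lam coupling arylates the phenol oxygen at room temperature with air returning copper to the divalent state, tolerates 2,6-disubstituted phenols and leaves the C–Br bond untouched for step 14.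

Step 14
Reactants: 21 ring D phenol; 23 E–F bromide
Product: 24 1-(aryloxy)-2-[3,5-dimethoxy-4-(3,4,5-trimethoxyphenoxy)phenoxy]-3,4,5-trimethoxybenzene (pentadecamethyl ether of the target)
Conditions: CuI (20 mol%), picolinic acid (40 mol%), K3PO4, DMSO, 100 to 110 °C, argon
Reagents that add atoms: none
Why: Ullmann diaryl ether synthesis of the same type as steps 2 and 4 should join the di-ortho-substituted ring D phenoxide to the bromide of ring E, whose C–Br carbon has no ortho substituent.

Step 15
Reactants: 24 pentadecamethyl ether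
Product: 26 CNP0175585.0, via aryloxydibromoborane ester 25 (not isolated)
Conditions: BBr3 (excess), CH2Cl2, −78 °C to rt; then H2O, 0 °C; degassed solvents
Reagents that add atoms: none
Why: BBr3 cleaves aryl methyl ethers through aryloxyboron bromides (written as the idealised fully borylated ester 25) that hydrolyse on work-up, and it leaves diaryl ether bonds intact.

**Compound list**

1 | 4-bromo-2,6-dimethoxyphenol | COc1cc(Br)cc(OC)c1O | starting material
2 | 2-(benzyloxy)-5-bromo-1,3-dimethoxybenzene | COc1cc(Br)cc(OC)c1OCc1ccccc1 | intermediate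
3 | 2,4,6-trimethoxyphenol | COc1cc(OC)c(O)c(OC)c1 | starting material
4 | 2-(benzyloxy)-1,3-dimethoxy-5-(2,4,6-trimethoxyphenoxy)benzene | COc1cc(OC)c(Oc2cc(OC)c(OCc3ccccc3)c(OC)c2)c(OC)c1 | intermediate
5 | 2,6-dimethoxy-4-(2,4,6-trimethoxyphenoxy)phenol | COc1cc(OC)c(Oc2cc(OC)c(O)c(OC)c2)c(OC)c1 | intermediate
6 | 2-[4-(benzyloxy)-3,5-dimethoxyphenoxy]-1,3-dimethoxy-5-(2,4,6-trimethoxyphenoxy)benzene | COc1cc(OC)c(Oc2cc(OC)c(Oc3cc(OC)c(OCc4ccccc4)c(OC)c3)c(OC)c2)c(OC)c1 | intermediate
7 | 4-[2,6-dimethoxy-4-(2,4,6-trimethoxyphenoxy)phenoxy]-2,6-dimethoxyphenol (ArOH) | COc1cc(OC)c(Oc2cc(OC)c(Oc3cc(OC)c(O)c(OC)c3)c(OC)c2)c(OC)c1 | intermediate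
8 | (E)-1,2-dichlorovinyl ether of 7 | Cl/C=C(/Cl)Oc1c(OC)cc(Oc2c(OC)cc(Oc3c(OC)cc(OC)cc3OC)cc2OC)cc1OC | intermediate
9 | chloroethynyl ether of 7 (ArO–C≡C–Cl) | ClC#COc1c(OC)cc(Oc2c(OC)cc(Oc3c(OC)cc(OC)cc3OC)cc2OC)cc1OC | intermediate
10 | lithium aryloxyacetylide (ArO–C≡C–Li) | [Li]C#COc1c(OC)cc(Oc2c(OC)cc(Oc3c(OC)cc(OC)cc3OC)cc2OC)cc1OC | intermediate
11 | ethynyl ether of 7 (ArO–C≡CH) | C#COc1c(OC)cc(Oc2c(OC)cc(Oc3c(OC)cc(OC)cc3OC)cc2OC)cc1OC | intermediate
12 | tributyl[1-(aryloxy)vinyl]stannane | C=C(Oc1c(OC)cc(Oc2c(OC)cc(Oc3c(OC)cc(OC)cc3OC)cc2OC)cc1OC)[Sn](CCCC)(CCCC)CCCC | intermediate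
13 | dimethyl squarate (3,4-dimethoxycyclobut-3-ene-1,2-dione) | COC1=C(OC)C(=O)C1=O | starting material
14 | 1-(aryloxy)vinyllithium | [Li]C(=C)Oc1c(OC)cc(Oc2c(OC)cc(Oc3c(OC)cc(OC)cc3OC)cc2OC)cc1OC | intermediate
15 | lithium alkoxide of 4-hydroxy-2,3-dimethoxy-4-[1-(aryloxy)vinyl]cyclobut-2-en-1-one (racemic) | [Li]OC1(C(=C)Oc2c(OC)cc(Oc3c(OC)cc(Oc4c(OC)cc(OC)cc4OC)cc3OC)cc2OC)C(OC)=C(OC)C1=O | intermediate
16 | 4-[(tert-butyldimethylsilyl)oxy]-2,3-dimethoxy-4-[1-(aryloxy)vinyl]cyclobut-2-en-1-one (racemic) | O=C1C(OC)=C(OC)C1(O[Si](C)(C)C(C)(C)C)C(=C)Oc2c(OC)cc(Oc3c(OC)cc(Oc4c(OC)cc(OC)cc4OC)cc3OC)cc2OC | intermediate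
17 | (3Z)-4-[(tert-butyldimethylsilyl)oxy]-2,3-dimethoxy-5-(aryloxy)hexa-1,3,5-trien-1-one (dienylketene) | O=C=C(OC)/C(OC)=C(O[Si](C)(C)C(C)(C)C)\C(=C)Oc1c(OC)cc(Oc2c(OC)cc(Oc3c(OC)cc(OC)cc3OC)cc2OC)cc1OC | intermediate
18 | 4-[(tert-butyldimethylsilyl)oxy]-2,3-dimethoxy-5-(aryloxy)cyclohexa-2,4-dien-1-one | O=C1CC(Oc2c(OC)cc(Oc3c(OC)cc(Oc4c(OC)cc(OC)cc4OC)cc3OC)cc2OC)=C(O[Si](C)(C)C(C)(C)C)C(OC)=C1OC | intermediate
19 | 4-[(tert-butyldimethylsilyl)oxy]-2,3-dimethoxy-5-(aryloxy)phenol | Oc1cc(Oc2c(OC)cc(Oc3c(OC)cc(Oc4c(OC)cc(OC)cc4OC)cc3OC)cc2OC)c(O[Si](C)(C)C(C)(C)C)c(OC)c1OC | intermediate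
20 | tert-butyldimethylsilyl ether of 2,3,4-trimethoxy-6-(aryloxy)phenol | COc1cc(Oc2c(OC)cc(Oc3c(OC)cc(Oc4c(OC)cc(OC)cc4OC)cc3OC)cc2OC)c(O[Si](C)(C)C(C)(C)C)c(OC)c1OC | intermediate
21 | 2,3,4-trimethoxy-6-(aryloxy)phenol | COc1cc(Oc2c(OC)cc(Oc3c(OC)cc(Oc4c(OC)cc(OC)cc4OC)cc3OC)cc2OC)c(O)c(OC)c1OC | intermediate
22 | 3,4,5-trimethoxyphenylboronic acid | COc1cc(B(O)O)cc(OC)c1OC | starting material
23 | 5-bromo-1,3-dimethoxy-2-(3,4,5-trimethoxyphenoxy)benzene | COc1cc(Br)cc(OC)c1Oc1cc(OC)c(OC)c(OC)c1 | intermediate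
24 | 1-(aryloxy)-2-[3,5-dimethoxy-4-(3,4,5-trimethoxyphenoxy)phenoxy]-3,4,5-trimethoxybenzene (pentadecamethyl ether of the target) | COc1cc(Oc2c(OC)cc(Oc3c(OC)cc(Oc4c(OC)cc(OC)cc4OC)cc3OC)cc2OC)c(Oc2cc(OC)c(Oc3cc(OC)c(OC)c(OC)c3)c(OC)c2)c(OC)c1OC | intermediate
25 | pentadecakis(O-dibromoboryl) ester of the target (idealised borate ester before hydrolysis) | BrB(Br)Oc1cc(Oc2c(OB(Br)Br)cc(Oc3c(OB(Br)Br)cc(Oc4c(OB(Br)Br)cc(OB(Br)Br)cc4OB(Br)Br)cc3OB(Br)Br)cc2OB(Br)Br)c(Oc2cc(OB(Br)Br)c(Oc3cc(OB(Br)Br)c(OB(Br)Br)c(OB(Br)Br)c3)c(OB(Br)Br)c2)c(OB(Br)Br)c1OB(Br)Br | intermediate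
26 | CNP0175585.0 (hexameric phlorethol with rings A to F, fifteen free OH) | Oc1cc(O)c(Oc2cc(O)c(Oc3cc(O)c(Oc4cc(O)c(O)c(O)c4Oc4cc(O)c(Oc5cc(O)c(O)c(O)c5)c(O)c4)c(O)c3)c(O)c2)c(O)c1 | target

**Count**

Total steps: 15. Longest linear sequence: 14 steps (steps 1 to 12, then 14 and 15); step 13 is a one-step side branch.

**Steps most likely to fail**

Step 9. The 1-aryloxyvinyllithium may be lost before it meets the squarate, by α-elimination of lithium aryloxide from this carbenoid-like species or by proton transfer from the arene C–H positions flanked by two oxygens. A second addition to the squarate is also possible. The fallback replaces the lithium reagent by a less basic magnesium reagent; it sets out from stannane 12 and comes back at 16. Iododestannylation of 12 (I2, CH2Cl2, 0 °C) should give the 1-iodovinyl aryl ether F1, which is used crude. Iodine–magnesium exchange with i-PrMgCl·LiCl (THF, −40 °C) should give 1-(aryloxy)vinylmagnesium chloride F2. Addition to dimethyl squarate 13 at −40 °C gives the chloromagnesium alkoxide adduct F3, and aqueous NH4Cl releases the 4-hydroxycyclobutenone F4. Silylation with TBSOTf and 2,6-lutidine (CH2Cl2, −78 °C) then gives 16.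

Step 14. The copper-catalysed C–O bond formation may stall at the di-ortho-substituted, electron-rich ring D phenoxide, with reductive loss of bromine from 23 at the temperature required. The fallback turns the electrophile into a boron nucleophile and couples oxidatively at room temperature; it sets out from bromide 23 (with phenol 21) and comes back at 24. Bromine–lithium exchange on 23 (n-BuLi, THF, −78 °C) gives the E–F aryllithium F5. Trapping with B(OiPr)3 gives the lithium aryltriisopropoxyborate F6, and aqueous HCl liberates the E–F boronic acid F7. Chan–Lam coupling of F7 with 21 (Cu(OAc)2, pyridine, 4 Å molecular sieves, CH2Cl2, air, rt), the kind of coupling used in step 13, should give 24.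

Step 15. Cleavage of fifteen methyl ethers may stop short, and the free polyphenol may be oxidised by air during work-up and chromatography, so that the product cannot be separated from partly methylated congeners. The fallback isolates the product through a stable derivative; it sets out from the crude demethylation mixture obtained from 24 and comes back at pure 26. The crude polyphenol is acetylated at once (Ac2O, pyridine, DMAP cat., rt) to the pentadecaacetate F8, which can be purified on silica without oxidation. Acid-catalysed methanolysis (HCl in degassed MeOH, 0 °C to rt) then removes the acetates and releases 26 with only volatile co-products.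

**Further compounds**

F1 | step 9 | 1-iodovinyl aryl ether ArO–C(I)=CH2 | C=C(I)Oc1c(OC)cc(Oc2c(OC)cc(Oc3c(OC)cc(OC)cc3OC)cc2OC)cc1OC
F2 | step 9 | 1-(aryloxy)vinylmagnesium chloride | C=C([Mg]Cl)Oc1c(OC)cc(Oc2c(OC)cc(Oc3c(OC)cc(OC)cc3OC)cc2OC)cc1OC
F3 | step 9 | chloromagnesium alkoxide of 4-hydroxy-2,3-dimethoxy-4-[1-(aryloxy)vinyl]cyclobut-2-en-1-one (racemic) | Cl[Mg]OC1(C(=C)Oc2c(OC)cc(Oc3c(OC)cc(Oc4c(OC)cc(OC)cc4OC)cc3OC)cc2OC)C(OC)=C(OC)C1=O
F4 | step 9 | 4-hydroxy-2,3-dimethoxy-4-[1-(aryloxy)vinyl]cyclobut-2-en-1-one (racemic) | O=C1C(OC)=C(OC)C1(O)C(=C)Oc2c(OC)cc(Oc3c(OC)cc(Oc4c(OC)cc(OC)cc4OC)cc3OC)cc2OC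
F5 | step 14 | [3,5-dimethoxy-4-(3,4,5-trimethoxyphenoxy)phenyl]lithium | [Li]c1cc(OC)c(Oc2cc(OC)c(OC)c(OC)c2)c(OC)c1
F6 | step 14 | lithium [3,5-dimethoxy-4-(3,4,5-trimethoxyphenoxy)phenyl]triisopropoxyborate | [Li+].CC(C)O[B-](OC(C)C)(OC(C)C)c1cc(OC)c(Oc2cc(OC)c(OC)c(OC)c2)c(OC)c1
F7 | step 14 | [3,5-dimethoxy-4-(3,4,5-trimethoxyphenoxy)phenyl]boronic acid | OB(O)c1cc(OC)c(Oc2cc(OC)c(OC)c(OC)c2)c(OC)c1
F8 | step 15 | pentadecaacetate of CNP0175585.0 | CC(=O)Oc1cc(OC(C)=O)c(Oc2cc(OC(C)=O)c(Oc3cc(OC(C)=O)c(Oc4cc(OC(C)=O)c(OC(C)=O)c(OC(C)=O)c4Oc4cc(OC(C)=O)c(Oc5cc(OC(C)=O)c(OC(C)=O)c(OC(C)=O)c5)c(OC(C)=O)c4)c(OC(C)=O)c3)c(OC(C)=O)c2)c(OC(C)=O)c1
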